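## Retrosynthetic overview
1. Disconnect the furan ring (C3–C3a and C2–O): a radical [3+2] annulation of 2-(1,1-dimethylallyl)phloroglucinol (**6**) with terminal aryl alkyne **10**.
2. Alkyne **10** comes from 5-ethynylresorcinol (**8**) by C-diprenylation, then acid-catalysed mono-cyclisation of one prenyl group to the 2,2-dimethylchroman.
3. Triol **6** comes from Claisen rearrangement of the aryl prenyl ether of Bpin-resorcinol **2**, then C–B oxidation to the third OH. Both fragments derive from one Ir-borylated resorcinol.
4. Ring order: both benzene rings are already present, the chroman ring forms in Step 7, and the furan ring forms last (Step 8, key radical step).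

Assumptions: the target has no stereocentres. Resorcinol is borylated unprotected, via transient ArO–Bpin, at the only unhindered C–H (C5).

## Route

**Step 1**
Reactants: 1 resorcinol
Product: 2 5-(pinacolatoboryl)benzene-1,3-diol
Conditions: [Ir(OMe)(cod)]2 (1.5 mol%), dtbpy (3 mol%), HBpin (2.2 equiv), B2pin2 (1.1 equiv), THF, 80 °C; then aq. NH4Cl
Reagents that add atoms: B2pin2, CC1(C)OB(OC1(C)C)B2OC(C)(C)C(C)(C)O2 (delivers Bpin). HBpin only forms transient O–Bpin groups that are hydrolysed on work-up.
Why: Sterically controlled Ir-catalysed C–H borylation reaches only C5, because C2, C4 and C6 are flanked by OBpin groups. This installs the carbon handle, and later the third oxygen, meta to both OH groups.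

**Step 2**
Reactants: 2 Bpin-resorcinol; 3 prenyl bromide
Product: 4 3-(3-methylbut-2-enyloxy)-5-(Bpin)phenol
Conditions: 3 (0.9 equiv), K2CO3 (1.0 equiv), acetone, 50 °C
Reagents that add atoms: 3 prenyl bromide, CC(C)=CCBr (a listed reactant)
Why: Williamson O-alkylation of the two equivalent phenols. Limiting halide gives statistical mono-ether and recoverable diol.

**Step 3**
Reactants: 4
Product: 5 2-(2-methylbut-3-en-2-yl)-5-(Bpin)benzene-1,3-diol
Conditions: PhNEt2, 150 °C, sealed tube or microwave, 2 h
Reagents that add atoms: none
Why: Aromatic Claisen [3,3] rearrangement of an aryl prenyl ether delivers the 1,1-dimethylallyl (reverse-prenyl) group. It goes to the doubly oxygenated C2, because the Bpin at C5 disfavours C6, and the product carbon is achiral (gem-dimethyl).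

**Step 4**
Reactants: 5
Product: 6 2-(2-methylbut-3-en-2-yl)benzene-1,3,5-triol
Conditions: NaBO3·4H2O (3 equiv), THF/H2O 1:1, rt, 1 h, N2; crude used immediately
Reagents that add atoms: sodium perborate as H2O2 equivalent, OO (supplies the new phenolic O)
Why: Perborate oxidation of the C–B bond gives the phenol, converting the resorcinol into the phloroglucinol pattern that a resorcinol cannot reach by electrophilic substitution.

**Step 5**
Reactants: 2 Bpin-resorcinol; 7 (bromoethynyl)trimethylsilane
Product: 8 5-ethynylbenzene-1,3-diol
Conditions: Pd(OAc)2 (5 mol%), SPhos (10 mol%), K3PO4 (3 equiv), dioxane/H2O 4:1, 80 °C; then K2CO3, MeOH, rt (one pot)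
Reagents that add atoms: 7, C[Si](C)(C)C#CBr (a listed reactant; SiMe3 is lost in the one-pot desilylation)
Why: Suzuki–Miyaura sp2–sp alkynylation of the aryl boronate with a 1-bromoalkyne, followed by C–Si methanolysis, gives the terminal aryl alkyne.

**Step 6**
Reactants: 8; 3 prenyl bromide
Product: 9 5-ethynyl-4,6-bis(3-methylbut-2-enyl)benzene-1,3-diol
Conditions: 3 (2.3 equiv), KOH (2.5 equiv), H2O/MeOH 4:1, 0 °C to rt, 6 h
Reagents that add atoms: 3, CC(C)=CCBr (a listed reactant)
Why: In protic medium resorcinol dianions alkylate at carbon (C-alkylation). Attack occurs at C4 and C6 (ortho to one OH, para to the other), which flank only a linear, unhindered alkyne.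

**Step 7**
Reactants: 9
Product: 10 5-ethynyl-6-(3-methylbut-2-enyl)-2,2-dimethylchroman-7-ol
Conditions: p-TsOH·H2O (10 mol%), toluene, 50 °C, stopped at about 50% conversion; recover 9 and recycle
Reagents that add atoms: none (isomerisation)
Why: Acid-catalysed Markovnikov intramolecular hydroalkoxylation of an o-prenylphenol through the tertiary cation gives the 2,2-dimethylchroman. The two prenylphenol arms of 9 are equivalent, so partial conversion desymmetrises it without any regiochemical ambiguity.

**Step 8 (key radical step)**
Reactants: 6 triol; 10 aryl alkyne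
Product: 11 Artopetelin C
Conditions: 6 (2.0 equiv), 10 (1.0 equiv), Mn(OAc)3·2H2O (2.5 equiv), Cu(OAc)2 (0.5 equiv), AcOH, 60 °C, N2, 2 h
Reagents that add atoms: none (Mn(III) and Cu(II) are oxidants only)
Why: Proposed new method: Mn(III) enolises triol 6 to a C-centred radical flanked by two enol carbons, which adds to the unsubstituted terminus of alkyne 10 to give a linear α-aryl vinyl radical. Cu(II) oxidation and closure by the adjacent enol oxygen then aromatise to the 2-arylbenzofuran. The closest known reaction is the Mn(OAc)3/Cu(OAc)2 oxidative [3+2] of 1,3-dicarbonyls (4-hydroxycoumarin, dimedone) with alkynes to fused furans. Addition at the terminal carbon puts the aryl group at C2, closure through O1 puts the dimethylallyl group at C7, and no stereocentre is formed.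

## Compound list
1 | resorcinol | Oc1cccc(O)c1 | starting material
2 | 5-(Bpin)benzene-1,3-diol | Oc1cc(O)cc(B2OC(C)(C)C(C)(C)O2)c1 | intermediate
3 | prenyl bromide | CC(C)=CCBr | starting material
4 | 3-(prenyloxy)-5-(Bpin)phenol | CC(C)=CCOc1cc(O)cc(B2OC(C)(C)C(C)(C)O2)c1 | intermediate
5 | 2-(2-methylbut-3-en-2-yl)-5-(Bpin)benzene-1,3-diol | C=CC(C)(C)c1c(O)cc(B2OC(C)(C)C(C)(C)O2)cc1O | intermediate
6 | 2-(2-methylbut-3-en-2-yl)benzene-1,3,5-triol | C=CC(C)(C)c1c(O)cc(O)cc1O | intermediate
7 | (bromoethynyl)trimethylsilane | C[Si](C)(C)C#CBr | starting material
8 | 5-ethynylbenzene-1,3-diol | C#Cc1cc(O)cc(O)c1 | intermediate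
9 | 5-ethynyl-4,6-diprenylbenzene-1,3-diol | C#Cc1c(CC=C(C)C)c(O)cc(O)c1CC=C(C)C | intermediate
10 | 5-ethynyl-6-prenyl-2,2-dimethylchroman-7-ol | CC(C)=CCc1c(O)cc2OC(C)(C)CCc2c1C#C | intermediate
11 | Artopetelin C (achiral, no stereocentres) | C=CC(C)(C)c1c(O)cc(O)c2cc(-c3c(CC=C(C)C)c(O)cc4c3CCC(C)(C)O4)oc12 | target

## Totals
Total steps: 8. Longest linear sequence: 5 (Ir borylation, alkynylation, diprenylation, chroman cyclisation, radical annulation; the triol arm is also 5). Atom check: 6 (C11H14O3) + 10 (C18H22O2) − 2 H gives 11 (C29H34O5), a net two-electron oxidative annulation.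

Three steps most likely to fail:
1. **Step 8, radical annulation.** The prenyl alkene of 10 competes with the alkyne for the electrophilic radical, the triol can close through O1 or O5 (the O5 closure gives the 5-dimethylallyl regioisomer), and the free phenols are oxidisable. Fallback: use a low-valent-titanium (ketyl-radical) intramolecular oxo-ester coupling of the ring-B aroate of a 2-formylphenol. This couples carbonyls rather than adding radicals to alkenes, and it tolerates alkenes.
2. **Steps 6–7, diprenylation and desymmetrising cyclisation.** C- versus O-alkylation, the C2 side product and statistical mono-cyclisation limit the yield. Fallback: build the chroman first from 5-ethynylresorcinol and 3-methylbut-2-enal (chromene), then hydrogenate it. Install the second ring-B carbon unit by O-allylation, Claisen rearrangement, and cross-metathesis with 2-methyl-2-butene.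
3. **Step 3, Claisen rearrangement.** A quaternary centre must form next to an OH at 150 °C without cyclising to a dihydrobenzofuran or chroman, and C2 versus C6 selectivity must hold. Fallback: protect the diol as bis-TBS ethers and run a Lewis-acid-promoted (Et2AlCl or BCl3) Claisen at low temperature, or form the C–CMe2 bond by Pd- or Ir-catalysed reverse prenylation of the phloroglucinol.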